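**Strategy.** Ring C is disconnected between C2 and C3. C2 carries O1 and catechol ring B, so it can be carried as the carbonyl carbon of an aryl 3,4-bis(benzyloxy)benzoate, while C3 and C4 come from an allyl group placed beside O1 on ring A by Claisen rearrangement. In one operation, a Tebbe-mediated olefinic-ester cyclisation (carbonyl methylenation, then titanium-methylidene ring-closing metathesis) turns this ortho-allylaryl ester into an achiral flav-2-ene by forming C2=C3. Asymmetric hydroboration then sets C2 and puts oxygen on C3, oxidation and L-Selectride reduction invert C3 to the 2,3-cis alcohol, and acylation with protected 4-O-methylgallic acid and hydrogenolysis finish the synthesis.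

Key step: step 4

Assumption: compounds 1, 2, 5 and 13 are taken as commercially available.
Assumption: IpcBH2 made from (+)-α-pinene is taken to add to the C2=C3 enol ether with the facial sense known for 1-arylcycloalkenes, which corresponds to 2R,3S here; if the sense proves opposite, the reagent from (−)-α-pinene is used.

Step 1
Reactants: 1 3,5-bis(benzyloxy)phenol; 2 allyl bromide
Product: 3 1-(allyloxy)-3,5-bis(benzyloxy)benzene
Conditions: K2CO3, acetone, reflux
Reagents that add atoms: none
Why: Williamson ether synthesis: the potassium phenoxide of 1 should displace bromide from the primary allylic halide by SN2 at oxygen.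

Step 2
Reactants: 3 1-(allyloxy)-3,5-bis(benzyloxy)benzene
Product: 4 2-allyl-3,5-bis(benzyloxy)phenol
Conditions: N,N-diethylaniline, 190 °C, argon
Reagents that add atoms: none
Why: Aromatic Claisen rearrangement ([3,3]-sigmatropic shift, then tautomerisation) should move the allyl group to an ortho carbon, and since both ortho positions of 3 are equivalent by symmetry a single C-allylphenol is expected, with the future C4 and C3 next to the future O1.

Step 3
Reactants: 4 2-allyl-3,5-bis(benzyloxy)phenol; 5 3,4-bis(benzyloxy)benzoic acid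
Product: 6 2-allyl-3,5-bis(benzyloxy)phenyl 3,4-bis(benzyloxy)benzoate
Conditions: DCC, DMAP (cat.), CH2Cl2, 0 °C to rt
Reagents that add atoms: none
Why: Steglich esterification: DCC activates acid 5 and DMAP transfers the acyl group to the phenol oxygen, which becomes O1 while the carboxyl carbon becomes C2.

Step 4
Reactants: 6 2-allyl-3,5-bis(benzyloxy)phenyl 3,4-bis(benzyloxy)benzoate
Product: 8 5,7-bis(benzyloxy)-2-[3,4-bis(benzyloxy)phenyl]-4H-chromene, via vinyl ether 7 (not isolated)
Conditions: Tebbe reagent Cp2Ti(μ-CH2)(μ-Cl)AlMe2 (4 equiv), pyridine (cat.), THF, −40 °C to rt; then reflux, 0.01 M; work-up on basic alumina with Et3N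
Reagents that add atoms: none
Why: The Tebbe reagent delivers titanocene methylidene Cp2Ti=CH2, which converts the ester C=O of 6 into the aryl vinyl ether 7 through an oxatitanacyclobutane (carbonyl methylenation, as in the standard conversion of phenyl benzoate into 1-phenoxystyrene); on heating, further titanium methylidene takes up the terminal allyl olefin, and the resulting titanium alkylidene closes on the 1,1-disubstituted enol ether by [2+2] cycloaddition and cycloreversion, expelling ethylene and forming the C2=C3 bond. The closest known reaction type is the Tebbe-mediated olefinic-ester cyclisation, which turns olefinic esters directly into six- and seven-membered cyclic enol ethers. Ring C is closed by ring-closing olefin metathesis to a six-membered ring; the ortho-disubstituted arene of ring A holds the two alkenes as a rigid 1,6-diene, so ring closure should outrun oligomerisation at high dilution. No stereocenter is formed: 8 is achiral with a planar C2=C3 enol ether, and C2 and C3 are set in steps 5 and 7. The step needs chemoselectivity for the ester carbonyl, which is the only C=O in 6 (benzyl ethers and arenes are inert to the titanium methylidene), and it needs the double bond to stay at C2=C3, which the metathesis mechanism fixes and the amine-buffered basic work-up should preserve.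

Step 5
Reactants: 8 5,7-bis(benzyloxy)-2-[3,4-bis(benzyloxy)phenyl]-4H-chromene
Product: 10 (2R,3S)-5,7-bis(benzyloxy)-2-[3,4-bis(benzyloxy)phenyl]chroman-3-ol, via organoborane 9 (not isolated)
Conditions: IpcBH2 (1.2 equiv, from (+)-α-pinene), THF, −25 °C; then NaOH aq, H2O2, 0 °C to rt
Reagents that add atoms: hydrogen peroxide, OO
Why: Asymmetric hydroboration–oxidation with monoisopinocampheylborane: boron should add to C3 (the β-carbon of the enol ether) and hydrogen to C2 in a syn fashion on the alkene face selected by the isopinocampheyl group, which sets 2R and the 2,3-trans relation, and alkaline peroxide then replaces boron by OH with retention (3S).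

Step 6
Reactants: 10 (2R,3S)-5,7-bis(benzyloxy)-2-[3,4-bis(benzyloxy)phenyl]chroman-3-ol
Product: 11 (2R)-5,7-bis(benzyloxy)-2-[3,4-bis(benzyloxy)phenyl]chroman-3-one
Conditions: Dess–Martin periodinane, moist CH2Cl2, rt
Reagents that add atoms: none
Why: Dess–Martin oxidation converts the secondary alcohol into the ketone under near-neutral conditions at room temperature, under which the C2 stereocenter next to the new carbonyl should not enolise.

Step 7
Reactants: 11 (2R)-5,7-bis(benzyloxy)-2-[3,4-bis(benzyloxy)phenyl]chroman-3-one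
Product: 12 (2R,3R)-5,7-bis(benzyloxy)-2-[3,4-bis(benzyloxy)phenyl]chroman-3-ol
Conditions: LiBH(s-Bu)3 (L-Selectride), LiBr, THF, −78 °C; then H2O
Reagents that add atoms: none
Why: Diastereoselective ketone reduction with the bulky trialkylborohydride L-Selectride: hydride should attack C3 from the face opposite to ring B at C2 (equatorial attack on the half-chair), giving the axial 3R alcohol cis to the C2 aryl group, while low temperature keeps C2 from enolising.

Step 8
Reactants: 13 methyl 3,5-dihydroxy-4-methoxybenzoate
Product: 15 3,5-bis(benzyloxy)-4-methoxybenzoic acid, via methyl ester 14 (not isolated)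
Conditions: BnBr, K2CO3, DMF, 60 °C; then NaOH aq, MeOH, 60 °C; then HCl aq
Reagents that add atoms: benzyl bromide, BrCc1ccccc1; sodium hydroxide, [Na+].[OH-]
Why: Williamson O-benzylation of both phenols followed in the same pot by saponification of the methyl ester (acyl–oxygen cleavage by hydroxide) should give the protected acid.

Step 9
Reactants: 12 (2R,3R)-5,7-bis(benzyloxy)-2-[3,4-bis(benzyloxy)phenyl]chroman-3-ol; 15 3,5-bis(benzyloxy)-4-methoxybenzoic acid
Product: 16 (2R,3R)-5,7-bis(benzyloxy)-2-[3,4-bis(benzyloxy)phenyl]chroman-3-yl 3,5-bis(benzyloxy)-4-methoxybenzoate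
Conditions: DCC, DMAP, CH2Cl2, rt
Reagents that add atoms: none
Why: Steglich esterification acylates O3 without breaking the C3–O bond, so the 3R configuration is kept.

Step 10
Reactants: 16 (2R,3R)-5,7-bis(benzyloxy)-2-[3,4-bis(benzyloxy)phenyl]chroman-3-yl 3,5-bis(benzyloxy)-4-methoxybenzoate
Product: 17 epicatechin 3-O-(4-O-methylgallate)
Conditions: H2 (1 atm), Pd(OH)2/C, THF/MeOH, rt
Reagents that add atoms: none
Why: Catalytic hydrogenolysis over Pd(OH)2/C should cleave the six benzyl ethers while the ester, the methyl ether and the ring C2–O1 bond, which is cleaved more slowly, stay intact, so C2 and C3 are untouched.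

**Compound list**

1 | 3,5-bis(benzyloxy)phenol | Oc1cc(OCc2ccccc2)cc(OCc2ccccc2)c1 | starting material
2 | allyl bromide | C=CCBr | starting material
3 | 1-(allyloxy)-3,5-bis(benzyloxy)benzene | C=CCOc1cc(OCc2ccccc2)cc(OCc2ccccc2)c1 | intermediate
4 | 2-allyl-3,5-bis(benzyloxy)phenol | C=CCc1c(O)cc(OCc2ccccc2)cc1OCc1ccccc1 | intermediate
5 | 3,4-bis(benzyloxy)benzoic acid | OC(=O)c1ccc(OCc2ccccc2)c(OCc2ccccc2)c1 | starting material
6 | 2-allyl-3,5-bis(benzyloxy)phenyl 3,4-bis(benzyloxy)benzoate | C=CCc1c(OC(=O)c2ccc(OCc3ccccc3)c(OCc3ccccc3)c2)cc(OCc2ccccc2)cc1OCc1ccccc1 | intermediate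
7 | 2-allyl-3,5-bis(benzyloxy)phenyl 1-[3,4-bis(benzyloxy)phenyl]vinyl ether | C=CCc1c(OC(=C)c2ccc(OCc3ccccc3)c(OCc3ccccc3)c2)cc(OCc2ccccc2)cc1OCc1ccccc1 | intermediate
8 | 5,7-bis(benzyloxy)-2-[3,4-bis(benzyloxy)phenyl]-4H-chromene | C1=C(c2ccc(OCc3ccccc3)c(OCc3ccccc3)c2)Oc2cc(OCc3ccccc3)cc(OCc3ccccc3)c2C1 | intermediate
9 | (isopinocampheyl)[trans-5,7-bis(benzyloxy)-2-[3,4-bis(benzyloxy)phenyl]chroman-3-yl]borane, ring C configured as in 10 | C[C@H]1[C@H](B[C@H]2Cc3c(OCc4ccccc4)cc(OCc4ccccc4)cc3O[C@@H]2c2ccc(OCc3ccccc3)c(OCc3ccccc3)c2)C[C@@H]2C[C@H]1C2(C)C | intermediate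
10 | (2R,3S)-5,7-bis(benzyloxy)-2-[3,4-bis(benzyloxy)phenyl]chroman-3-ol | O[C@H]1Cc2c(OCc3ccccc3)cc(OCc3ccccc3)cc2O[C@@H]1c1ccc(OCc2ccccc2)c(OCc2ccccc2)c1 | intermediate
11 | (2R)-5,7-bis(benzyloxy)-2-[3,4-bis(benzyloxy)phenyl]chroman-3-one | O=C1Cc2c(OCc3ccccc3)cc(OCc3ccccc3)cc2O[C@@H]1c1ccc(OCc2ccccc2)c(OCc2ccccc2)c1 | intermediate
12 | (2R,3R)-5,7-bis(benzyloxy)-2-[3,4-bis(benzyloxy)phenyl]chroman-3-ol | O[C@@H]1Cc2c(OCc3ccccc3)cc(OCc3ccccc3)cc2O[C@@H]1c1ccc(OCc2ccccc2)c(OCc2ccccc2)c1 | intermediate
13 | methyl 3,5-dihydroxy-4-methoxybenzoate | COC(=O)c1cc(O)c(OC)c(O)c1 | starting material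
14 | methyl 3,5-bis(benzyloxy)-4-methoxybenzoate | COC(=O)c1cc(OCc2ccccc2)c(OC)c(OCc2ccccc2)c1 | intermediate
15 | 3,5-bis(benzyloxy)-4-methoxybenzoic acid | COc1c(OCc2ccccc2)cc(C(=O)O)cc1OCc1ccccc1 | intermediate
16 | (2R,3R)-5,7-bis(benzyloxy)-2-[3,4-bis(benzyloxy)phenyl]chroman-3-yl 3,5-bis(benzyloxy)-4-methoxybenzoate | COc1c(OCc2ccccc2)cc(C(=O)O[C@@H]2Cc3c(OCc4ccccc4)cc(OCc4ccccc4)cc3O[C@@H]2c2ccc(OCc3ccccc3)c(OCc3ccccc3)c2)cc1OCc1ccccc1 | intermediate
17 | epicatechin 3-O-(4-O-methylgallate), (2R,3R) | COc1c(O)cc(C(=O)O[C@@H]2Cc3c(O)cc(O)cc3O[C@@H]2c2ccc(O)c(O)c2)cc1O | target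

**Step count.** Total: 10 steps. Longest linear sequence: 9 steps (steps 1 to 7, 9 and 10); step 8 is a one-step side branch.

**Steps most likely to fail**

Step 4. The titanium methylidene may stop at the acyclic vinyl ether 7, because the hindered 1,1-disubstituted aryl enol ether is slow to enter the titanacyclobutane. Titanium hydride species may also move the allyl double bond into conjugation with ring A. Fallback: from 6, Lemieux–Johnson cleavage of the allyl olefin (OsO4 cat., NaIO4, 2,6-lutidine, dioxane/H2O) should give 3,5-bis(benzyloxy)-2-(2-oxoethyl)phenyl 3,4-bis(benzyloxy)benzoate F1. An intramolecular McMurry-type ester–aldehyde coupling with low-valent titanium (TiCl3, Zn–Cu couple, DME, reflux, high dilution) should then form C2=C3 reductively and return to 8.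

Step 5. The chiral borane may discriminate poorly between the two faces of this enol ether, so that 10 and then 11 are carried on with low enantiomeric purity. Fallback: from 11, step 7 is replaced by a Noyori asymmetric hydrogenation under dynamic kinetic resolution (RuCl2[(S)-xylbinap][(S)-daipen], KOtBu, iPrOH, H2; the mirror-image catalyst if the sense proves opposite). The base equilibrates 11 with its enantiomer, (2S)-5,7-bis(benzyloxy)-2-[3,4-bis(benzyloxy)phenyl]chroman-3-one F2, through the C2 enolate, and the catalyst should reduce only the 2R ketone to the cis alcohol. The route is rejoined at 12, with the enantiomeric purity now set by the catalyst and not by the borane.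

Step 10. Hydrogenolysis of the benzylic C2–O1 bond of ring C may compete with removal of the six benzyl ethers, or debenzylation may stall at partly protected material. Fallback: from 16, Lewis-acid debenzylation with BCl3 and pentamethylbenzene as cation scavenger (CH2Cl2, −78 °C) should give 17 directly without a reductive step; no new compound lies on this path.

**Further compounds**

F1 | step 4 | 3,5-bis(benzyloxy)-2-(2-oxoethyl)phenyl 3,4-bis(benzyloxy)benzoate | O=CCc1c(OC(=O)c2ccc(OCc3ccccc3)c(OCc3ccccc3)c2)cc(OCc2ccccc2)cc1OCc1ccccc1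
F2 | step 5 | (2S)-5,7-bis(benzyloxy)-2-[3,4-bis(benzyloxy)phenyl]chroman-3-one | O=C1Cc2c(OCc3ccccc3)cc(OCc3ccccc3)cc2O[C@H]1c1ccc(OCc2ccccc2)c(OCc2ccccc2)c1
F0 | step 10 | none | none
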